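**Strategy**

The two fisetinidol units are traced back, through acid-catalysed arylation of (+)-catechin at C8 and C6, to one flavan-3,4-diol and so to its C4 ketone. The key step exploits that carbonyl in pyran ring C (O1, C2, C3, C4, C4a, C8a): it acidifies C3–H and activates an ortho C8a–F bond. The dianion of an open-chain α-hydroxy 2-fluoroaryl ketone adds to 3,4-bis(benzyloxy)benzaldehyde (C2–C3 bond), and the aldolate oxygen, the future O1, then displaces fluoride at C8a, closing ring C as the trans-dihydroflavonol in one operation. A ruthenium-catalysed kinetic resolution supplies the single enantiomer.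

Key step: step 2

Remark: flavan numbering is used throughout (O1, C2, C3, C4, C4a, C5 to C8, C8a; ring B carbons primed). Compounds 1, 2, 7 and 15 are taken as commercially available.

**Route**

Step 1
Reactants: 1 4-(benzyloxy)-1-bromo-2-fluorobenzene; 2 2-[(tert-butyldimethylsilyl)oxy]-N-methoxy-N-methylacetamide
Product: 6 1-[4-(benzyloxy)-2-fluorophenyl]-2-hydroxyethan-1-one, via arylmagnesium chloride 3 (not isolated), via magnesium-chelated tetrahedral adduct 4 (not isolated), via silyl-protected hydroxy ketone 5 (not isolated)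
Conditions: i-PrMgCl·LiCl (1.1 equiv), THF, −15 °C; 2, −15 → 0 °C; then 1 M HCl, MeOH, 25 °C
Reagents that add atoms: none
Why: Bromine–magnesium exchange and Weinreb ketone synthesis should stop at the ketone because chelate 4 survives until the acidic work-up, which also removes the primary silyl ether in the same pot; the low temperature keeps the ortho-fluoro Grignard reagent from eliminating to an aryne, and no stereocentre is formed.

Step 2
Reactants: 6 1-[4-(benzyloxy)-2-fluorophenyl]-2-hydroxyethan-1-one; 7 3,4-bis(benzyloxy)benzaldehyde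
Product: 11 rac-(2R,3R)-7-(benzyloxy)-2-[3,4-bis(benzyloxy)phenyl]-3-hydroxy-2,3-dihydro-4H-chromen-4-one (racemic trans isomer), via dilithium enediolate 8 (not isolated), via dilithium aldol dialkoxide 9 (not isolated), via lithium 3-alkoxide 10 (not isolated)
Conditions: LiN(i-Pr)2 (2.0 equiv), THF, −78 °C; 7 (1.0 equiv), −78 °C; DMPU, −78 → 25 °C; re-cool to −40 °C, aq. NH4Cl
Reagents that add atoms: none
Why: LiN(i-Pr)2 turns 6 into the chelated dilithium (Z)-enediolate 8, whose carbon C3 adds to aldehyde 7 (aldol addition, C2–C3 bond) to give dialkoxide 9, and on warming with DMPU the C2 alkoxide attacks C8a, ortho to the lithium-coordinated C4 carbonyl, and expels fluoride through a Meisenheimer complex (intramolecular SNAr, O1–C8a bond). The closest known reaction types are the aldol addition of α-hydroxy ketone dianions and the SNAr etherification of 2-fluoroaryl ketones used to close chromones and xanthones. Ring C closes as a six-membered ring by attack of the alkoxide on the sp2 carbon C8a (addition–elimination, the charge being taken up through C4a by the C4 carbonyl). C2 and C3 arise in the aldol step and are sorted at ring closure: the dialkoxides can equilibrate by retro-aldol, and the chair-like closure that keeps O3 chelated to the carbonyl and the aryl group equatorial should lead to the 2,3-trans isomer, as the racemate because no chiral element is present, while any cis isomer stays epimerisable at C3 and would be levelled by the triethylamine of step 3. The step needs the C2 alkoxide and not the C3 alkoxide to arylate: lithium chelation between O3 and the carbonyl oxygen holds O3 away from C8a, and the five-membered closure is the more strained one. Leaving the C3 hydroxyl free is deliberate, because the product is formed as its lithium 3-alkoxide 10, which alkoxide bases cannot enolise at C3 in this aprotic medium, so the E1cB ring opening to a chalcone that 3-O-alkyl flavanones undergo under base is shut off until the cold quench.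

Step 3
Reactants: 11 rac-(2R,3R)-7-(benzyloxy)-2-[3,4-bis(benzyloxy)phenyl]-3-hydroxy-2,3-dihydro-4H-chromen-4-one
Product: 12 (2R,3R)-7-(benzyloxy)-2-[3,4-bis(benzyloxy)phenyl]-3-hydroxy-2,3-dihydro-4H-chromen-4-one
Conditions: RuCl[(R,R)-TsDPEN](p-cymene) (1 mol%), HCO2H/Et3N (5:2), CH2Cl2, 25 °C, stopped just past half conversion; chromatography
Reagents that add atoms: none
Why: Noyori asymmetric transfer hydrogenation run as a kinetic resolution should reduce the (2S,3S)-ketone, for which the catalyst-preferred carbonyl face coincides with the substrate-preferred axial hydride delivery, much faster than the (2R,3R)-ketone, which is recovered unchanged and separated from the more polar diol; no new stereocentre is created in 12, and the hand of the catalyst is to be confirmed on a small sample.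

Step 4
Reactants: 12 (2R,3R)-7-(benzyloxy)-2-[3,4-bis(benzyloxy)phenyl]-3-hydroxy-2,3-dihydro-4H-chromen-4-one
Product: 13 (2R,3R)-2-(3,4-dihydroxyphenyl)-3,7-dihydroxy-2,3-dihydro-4H-chromen-4-one ((+)-fustin)
Conditions: H2 (1 atm), Pd/C (10 wt%), EtOAc/MeOH, 25 °C
Reagents that add atoms: none
Why: Hydrogenolysis should cleave the three aryl benzyl ethers while the conjugated C4 ketone (a vinylogous ester through O1 and the C7 oxygen) and the cyclic C2–O1 ether are left alone, and C2 and C3 are not touched under these neutral conditions.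

Step 5
Reactants: 13 (+)-fustin
Product: 14 (2R,3S,4R)-2-(3,4-dihydroxyphenyl)-3,4-dihydro-2H-chromene-3,4,7-triol ((+)-mollisacacidin)
Conditions: NaBH4 (excess), EtOH, 0 → 25 °C; AcOH to pH 6, extraction with EtOAc
Reagents that add atoms: none
Why: Borohydride reduction of the C4 ketone should deliver hydride axially, anti to the axial C3–H of the diequatorial half-chair, giving the equatorial 4-hydroxyl trans to the 3-hydroxyl (4R); a minor C4 epimer would not matter because C4 is ionised in the next step.

Step 6
Reactants: 14 (+)-mollisacacidin (2.3 equiv); 15 (+)-catechin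
Product: 18 fisetinidol-(4α→6)-catechin-(8←4α)-fisetinidol (the target), via C4 benzylic cation 16 (not isolated), via fisetinidol-(4α→8)-catechin 17 (not isolated)
Conditions: 0.1 M aq. HCl, 25 °C, monitored by HPLC; Sephadex LH-20 (EtOH), then preparative reversed-phase HPLC
Reagents that add atoms: none
Why: Acid-catalysed ionisation of the C4 hydroxyl gives cation 16, stabilised by the para 7-hydroxyl and by O1, which should arylate the phloroglucinol ring A of catechin first at C8 and then at C6 (Friedel–Crafts alkylation), each time anti to the C3 hydroxyl so that both new C4 centres are 4α (3,4-trans, 4S), the catechin ring being far more nucleophilic than the resorcinol rings of 14.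

**Compound list**

1 | 4-(benzyloxy)-1-bromo-2-fluorobenzene | Brc1ccc(OCc2ccccc2)cc1F | starting material
2 | 2-[(tert-butyldimethylsilyl)oxy]-N-methoxy-N-methylacetamide | CON(C)C(=O)CO[Si](C)(C)C(C)(C)C | starting material
3 | [4-(benzyloxy)-2-fluorophenyl]magnesium chloride (LiCl complex) | Cl[Mg]c1ccc(OCc2ccccc2)cc1F | intermediate (not isolated)
4 | magnesium-chelated tetrahedral adduct of 3 and 2 | CON(C)C(O[Mg]Cl)(CO[Si](C)(C)C(C)(C)C)c1ccc(OCc2ccccc2)cc1F | intermediate (not isolated)
5 | 1-[4-(benzyloxy)-2-fluorophenyl]-2-[(tert-butyldimethylsilyl)oxy]ethan-1-one | O=C(CO[Si](C)(C)C(C)(C)C)c1ccc(OCc2ccccc2)cc1F | intermediate (not isolated)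
6 | 1-[4-(benzyloxy)-2-fluorophenyl]-2-hydroxyethan-1-one | O=C(CO)c1ccc(OCc2ccccc2)cc1F | intermediate
7 | 3,4-bis(benzyloxy)benzaldehyde | O=Cc1ccc(OCc2ccccc2)c(OCc2ccccc2)c1 | starting material
8 | dilithium (Z)-1-[4-(benzyloxy)-2-fluorophenyl]ethene-1,2-diolate | [Li+].[Li+].[O-]/C=C(\[O-])c1ccc(OCc2ccccc2)cc1F | intermediate (not isolated)
9 | dilithium 1-[3,4-bis(benzyloxy)phenyl]-3-[4-(benzyloxy)-2-fluorophenyl]-3-oxopropane-1,2-diolate (racemic, equilibrating syn/anti mixture) | [Li+].[Li+].[O-]C(c1ccc(OCc2ccccc2)c(OCc2ccccc2)c1)C([O-])C(=O)c1ccc(OCc2ccccc2)cc1F | intermediate (not isolated)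
10 | lithium 3-alkoxide of 11 (racemic, trans) | [Li+].c1ccccc1COc1ccc2c(c1)O[C@H](c1ccc(OCc3ccccc3)c(OCc3ccccc3)c1)[C@@H]([O-])C2=O.[Li+].c1ccccc1COc1ccc2c(c1)O[C@@H](c1ccc(OCc3ccccc3)c(OCc3ccccc3)c1)[C@H]([O-])C2=O | intermediate (not isolated)
11 | rac-(2R,3R)-7-(benzyloxy)-2-[3,4-bis(benzyloxy)phenyl]-3-hydroxy-2,3-dihydro-4H-chromen-4-one (both enantiomers, trans) | c1ccccc1COc1ccc2c(c1)O[C@H](c1ccc(OCc3ccccc3)c(OCc3ccccc3)c1)[C@@H](O)C2=O.c1ccccc1COc1ccc2c(c1)O[C@@H](c1ccc(OCc3ccccc3)c(OCc3ccccc3)c1)[C@H](O)C2=O | intermediate
12 | (2R,3R)-7-(benzyloxy)-2-[3,4-bis(benzyloxy)phenyl]-3-hydroxy-2,3-dihydro-4H-chromen-4-one | c1ccccc1COc1ccc2c(c1)O[C@H](c1ccc(OCc3ccccc3)c(OCc3ccccc3)c1)[C@@H](O)C2=O | intermediate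
13 | (+)-fustin, (2R,3R)-2-(3,4-dihydroxyphenyl)-3,7-dihydroxy-2,3-dihydro-4H-chromen-4-one | Oc1ccc2c(c1)O[C@H](c1ccc(O)c(O)c1)[C@@H](O)C2=O | intermediate
14 | (+)-mollisacacidin, (2R,3S,4R)-2-(3,4-dihydroxyphenyl)-3,4-dihydro-2H-chromene-3,4,7-triol | Oc1ccc2c(c1)O[C@H](c1ccc(O)c(O)c1)[C@@H](O)[C@@H]2O | intermediate
15 | (+)-catechin, (2R,3S) | Oc1cc(O)c2c(c1)O[C@H](c1ccc(O)c(O)c1)[C@@H](O)C2 | starting material
16 | (2R,3S)-fisetinidol C4 benzylic cation (chloride) | Oc1ccc2c(c1)O[C@H](c1ccc(O)c(O)c1)[C@@H](O)[CH+]2.[Cl-] | intermediate (not isolated)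
17 | fisetinidol-(4α→8)-catechin | c1c(O)c2c(c([C@@H]3c4ccc(O)cc4O[C@H](c4ccc(O)c(O)c4)[C@H]3O)c1O)O[C@H](c1ccc(O)c(O)c1)[C@@H](O)C2 | intermediate (not isolated)
18 | fisetinidol-(4α→6)-catechin-(8←4α)-fisetinidol | Oc1ccc2c(c1)O[C@H](c1ccc(O)c(O)c1)[C@@H](O)[C@@H]2c1c(O)c2c(c([C@@H]3c4ccc(O)cc4O[C@H](c4ccc(O)c(O)c4)[C@H]3O)c1O)O[C@H](c1ccc(O)c(O)c1)[C@@H](O)C2 | target

**Step count and risks**

Total step count: 6. Longest linear sequence: 6 steps (1 → 6 → 11 → 12 → 13 → 14 → 18).

Steps most likely to fail:

1. Step 2. The ring may close through the wrong oxygen (five-membered closure by the C3 alkoxide, followed by dehydration to an aurone). Arylation of the lithium dialkoxide may also be so slow that retro-aldol, hydride transfer to the aldehyde, or enolisation and ring opening of the product on prolonged warming take over. The fallback sets out from 7 and comes back at 12. Commercial 1-[4-(benzyloxy)-2-hydroxyphenyl]ethan-1-one is protected with chloromethyl methyl ether and i-Pr2NEt as 1-[4-(benzyloxy)-2-(methoxymethoxy)phenyl]ethan-1-one F1. Claisen–Schmidt condensation of this ketone with 7 (KOH, EtOH) gives (E)-1-[4-(benzyloxy)-2-(methoxymethoxy)phenyl]-3-[3,4-bis(benzyloxy)phenyl]prop-2-en-1-one F2. Juliá–Colonna epoxidation (poly-L-leucine, urea–H2O2, DBU, THF) should give [(2R,3S)-3-[3,4-bis(benzyloxy)phenyl]oxiran-2-yl][4-(benzyloxy)-2-(methoxymethoxy)phenyl]methanone F3. HCl in MeOH/THF then removes the methoxymethyl group, and the freed phenol opens the epoxide at the benzylic carbon with inversion to give 12 directly, so that the resolution of step 3 is not needed on this path.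

2. Step 6. Arylation may be statistically incomplete or excessive (mono-adducts, higher oligomers through the resorcinol rings), and facial selectivity at C4 may be insufficient in either arylation, giving 4β epimers. The fallback sets out from 14 and comes back at 18. Compound 14 is converted with phenylmethanethiol and AcOH into (2R,3R)-4-(benzylsulfanyl)-2-(3,4-dihydroxyphenyl)-3,4-dihydro-2H-chromene-3,7-diol F4. Thiophilic activation of this thioether with AgBF4 in THF at 0 °C in the presence of an excess of 15 gives 17, which is now isolated on Sephadex LH-20. A second portion of the thioether with AgBF4 then arylates C6 of 17 to give 18, so the two interflavanyl bonds are made one at a time under neutral conditions.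

3. Step 3. The rate difference between the enantiomers may be too small, for example if the free C3 hydroxyl overrides catalyst control or if C3 epimerisation feeds a fast-reacting cis ketone, which would leave 12 of low enantiomeric purity. The fallback sets out from 11 and comes back at 12. The racemate is separated by preparative supercritical-fluid chromatography on an amylose tris(3,5-dimethylphenylcarbamate) phase (CO2/MeOH), and the (2R,3R)-enantiomer is taken on; this makes no new compound (F0).

**Further compounds**

F1 | step 2 | 1-[4-(benzyloxy)-2-(methoxymethoxy)phenyl]ethan-1-one | CC(=O)c1ccc(OCc2ccccc2)cc1OCOC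
F2 | step 2 | (E)-1-[4-(benzyloxy)-2-(methoxymethoxy)phenyl]-3-[3,4-bis(benzyloxy)phenyl]prop-2-en-1-one | COCOc1cc(OCc2ccccc2)ccc1C(=O)/C=C/c1ccc(OCc2ccccc2)c(OCc2ccccc2)c1
F3 | step 2 | [(2R,3S)-3-[3,4-bis(benzyloxy)phenyl]oxiran-2-yl][4-(benzyloxy)-2-(methoxymethoxy)phenyl]methanone | COCOc1cc(OCc2ccccc2)ccc1C(=O)[C@@H]1O[C@H]1c1ccc(OCc2ccccc2)c(OCc2ccccc2)c1
F0 | step 3 | none | none
F4 | step 6 | (2R,3R)-4-(benzylsulfanyl)-2-(3,4-dihydroxyphenyl)-3,4-dihydro-2H-chromene-3,7-diol (C4 epimers) | Oc1ccc2c(c1)O[C@H](c1ccc(O)c(O)c1)[C@@H](O)C2SCc1ccccc1
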